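**Plan**

1. Numbering the chain C1 (benzylic CH2) to C15 (carbinol carbon), the retrosynthesis cuts C4–C5 (allylboration of a C5 aldehyde), C13=C14 (aldol condensation of a C12/C13 methyl ketone) and, by a reverse 1,2-shift, the ring bond C7–C11.
2. Enabling feature: C11 carries a methyl and the C12 acyl group beside quaternary C7 inside ring C7–C11, which is the imprint of a 1,2-dimethylcyclohexene oxide contracted to a 1-acetyl-1-methylcyclopentane.
3. Forward: 2,6-dimethylcyclohexanone supplies the six-membered ring; allylation, triflation, ozonolysis/reduction, methylation, directed epoxidation and benzoylation lead to the epoxide, and BF3 contracts it to the cyclopentane, the only ring made (the arene is bought).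
4. The chain then grows outward: enone arm C13–C15 first (aldol, dehydration), then the C5 aldehyde is joined to a boronate carrying C1–C4 and the arene, followed by oxidation at C5 and global desilylation.
5. Stereochemistry: C7 from the Pd/(S)-phosphinooxazoline decarboxylative allylation; C11 relayed from C7 by hydroxyl-directed epoxidation and the anti 1,2-shift; 13E from E1cB dehydration; 2Z from the axial arylmethyl group in the chair allylboration.

Key step: step 8

Remark: the carbinol centres formed at C14 (step 11) and C5 (step 21) are left uncontrolled because both carbons become sp2 before the end; 2-allyl-6-methylphenol is taken as the arene source because para-oxidation then sets the second oxygen without a regiochemical choice.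

**Route**

Step 1
Reactants: 1 2,6-dimethylcyclohexan-1-one; 2 allyl chloroformate
Product: 3 2,6-dimethylcyclohex-1-en-1-yl prop-2-en-1-yl carbonate
Conditions: LiN(SiMe3)2, TMEDA, THF, −78 °C; then 2, −78 → 0 °C
Reagents that add atoms: none
Why: O-acylation of the lithium enolate of the symmetrical ketone by a chloroformate (enol carbonate formation) can give only one regioisomer, and TMEDA keeps the oxygen terminus the reactive site.

Step 2
Reactants: 3 2,6-dimethylcyclohex-1-en-1-yl prop-2-en-1-yl carbonate
Product: 4 (2S)-2,6-dimethyl-2-(prop-2-en-1-yl)cyclohexan-1-one (both epimers at the other alpha carbon)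
Conditions: Pd2(dba)3 (2.5 mol %), (S)-t-Bu-PHOX [(S)-4-tert-butyl-2-(2-diphenylphosphinophenyl)-4,5-dihydrooxazole] (6 mol %), THF, 25 °C
Reagents that add atoms: none
Why: Decarboxylative asymmetric allylic alkylation (Tsuji–Trost type) with zerovalent palladium recombines enolate and allyl fragment inside the chiral ligand sphere, which for 2-alkylcyclohexanone enol carbonates with the (S)-ligand should give the (S)-quaternary centre, here C7; the epimers at the remaining alpha methine converge in step 3.

Step 3
Reactants: 4 (2S)-2,6-dimethyl-2-(prop-2-en-1-yl)cyclohexan-1-one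
Product: 5 (6S)-2,6-dimethyl-6-(prop-2-en-1-yl)cyclohex-1-en-1-yl trifluoromethanesulfonate
Conditions: KN(SiMe3)2, THF, −78 → 0 °C; then PhNTf2, −78 °C → rt
Reagents that add atoms: N-phenylbis(trifluoromethanesulfonimide), FC(F)(F)S(=O)(=O)N(c1ccccc1)S(=O)(=O)C(F)(F)F
Why: Deprotonation is possible only at the remaining alpha methine, and O-sulfonylation of the enolate (enol triflate formation) should give the tetrasubstituted alkenyl triflate from either epimer of 4.

Step 4
Reactants: 5 (6S)-2,6-dimethyl-6-(prop-2-en-1-yl)cyclohex-1-en-1-yl trifluoromethanesulfonate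
Product: 7 (6S)-6-(2-hydroxyethyl)-2,6-dimethylcyclohex-1-en-1-yl trifluoromethanesulfonate, via oxoethyl triflate 6 (not isolated)
Conditions: O3, CH2Cl2/MeOH, −78 °C, stopped when the terminal alkene is consumed; Me2S, −78 → 0 °C; then NaBH4, 0 °C
Reagents that add atoms: ozone, [O-][O+]=O
Why: Electrophilic ozone should cleave the electron-rich terminal alkene much faster than the triflate-deactivated ring alkene (chemoselective ozonolysis), and borohydride reduction of the released aldehyde gives the two-carbon arm C6–C5 with the alkenyl triflate untouched.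

Step 5
Reactants: 7 (6S)-6-(2-hydroxyethyl)-2,6-dimethylcyclohex-1-en-1-yl trifluoromethanesulfonate
Product: 8 2-[(1S)-1,2,3-trimethylcyclohex-2-en-1-yl]ethan-1-ol
Conditions: MeZnCl (3 equiv), Pd(PPh3)4 (5 mol %), THF, 60 °C
Reagents that add atoms: methylzinc chloride, C[Zn]Cl
Why: Negishi cross-coupling of the alkenyl triflate with methylzinc chloride under zerovalent palladium installs the methyl group that becomes C13, a coupling established for hindered cyclohexenyl triflates and tolerant of the free hydroxyl.

Step 6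
Reactants: 8 2-[(1S)-1,2,3-trimethylcyclohex-2-en-1-yl]ethan-1-ol
Product: 9 2-[(1R,2S,6S)-1,2,6-trimethyl-7-oxabicyclo[4.1.0]heptan-2-yl]ethan-1-ol (epoxide oxygen cis to the hydroxyethyl arm)
Conditions: VO(acac)2 (5 mol %), t-BuOOH (in decane), CH2Cl2, 0 °C → rt
Reagents that add atoms: tert-butyl hydroperoxide, CC(C)(C)OO
Why: Hydroxyl-directed epoxidation through the vanadium alkoxide–peroxide complex should deliver oxygen to the face carrying the hydroxyethyl arm, so C7 sets both epoxide centres through the tether, and the syn relationship also forbids backside attack of the hydroxyl on the epoxide.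

Step 7
Reactants: 9 2-[(1R,2S,6S)-1,2,6-trimethyl-7-oxabicyclo[4.1.0]heptan-2-yl]ethan-1-ol
Product: 10 2-[(1R,2S,6S)-1,2,6-trimethyl-7-oxabicyclo[4.1.0]heptan-2-yl]ethyl benzoate
Conditions: BzCl, Et3N, DMAP (cat.), CH2Cl2, 0 °C → rt
Reagents that add atoms: benzoyl chloride, O=C(Cl)c1ccccc1
Why: Acylation of the primary alcohol (benzoate formation) under basic conditions masks the only nucleophile that could trap the cation of step 8 and gives an ester inert to BF3 and to the amide base of step 11.

Step 8
Reactants: 10 2-[(1R,2S,6S)-1,2,6-trimethyl-7-oxabicyclo[4.1.0]heptan-2-yl]ethyl benzoate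
Product: 11 2-[(1S,2S)-2-acetyl-1,2-dimethylcyclopentyl]ethyl benzoate
Conditions: BF3·OEt2 (0.3 equiv), CH2Cl2, −78 → −30 °C; Et3N, then aq NaHCO3
Reagents that add atoms: none
Why: BF3 binds the epoxide oxygen and, as one tertiary C–O bond lengthens, the ring bond on the neighbouring epoxide carbon migrates to the face opposite the departing oxygen while the other C–O bond becomes the C12 carbonyl, the Lewis-acid semipinacol (Meinwald) ring contraction known for 1,2-dimethylcyclohexene oxides. Ring C7–C11 is closed by this 1,2-alkyl shift, a contraction of the six-membered ring rather than an end-to-end cyclisation, with C7–C11 as the one new skeletal bond and the former epoxide carbon expelled as the acetyl group C12/C13. C11 is the only new stereocentre and is set by inversion at the migration terminus with retention at migrating C7, so the oxygen placed on the arm face in step 6 becomes cis methyl groups on C7 and C11, that is (7S,11S). Both ionisation modes converge: cleavage at the carbon remote from C7 sends quaternary C7 across, cleavage next to C7 sends the ring CH2 across, and each gives the same constitution and configuration. The step needs ring-bond migration to outrun methyl shift, proton loss to allylic alcohols and capture of an open cation, and this should be secured by the high migratory aptitude of fully substituted C7, relief of strain among three contiguous substituted ring carbons, low temperature in a non-basic solvent, and an ester-protected arm oxygen that cannot reach the rear face of the epoxide.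

Step 9
Reactants: 12 methyl 2-hydroxy-2-methylpropanoate
Product: 13 methyl 2-methyl-2-(triethylsilyloxy)propanoate
Conditions: Et3SiOTf, 2,6-lutidine, CH2Cl2, 0 °C
Reagents that add atoms: triethylsilyl trifluoromethanesulfonate, CC[Si](CC)(CC)OS(=O)(=O)C(F)(F)F
Why: Silylation with a silyl triflate and a hindered pyridine base is the standard protection of a tertiary alcohol, and the triethylsilyl ether should survive base, hydride and periodinane yet leave with fluoride at the end.

Step 10
Reactants: 13 methyl 2-methyl-2-(triethylsilyloxy)propanoate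
Product: 14 2-methyl-2-(triethylsilyloxy)propanal
Conditions: i-Bu2AlH (1.1 equiv), CH2Cl2, −78 °C; aq potassium sodium tartrate
Reagents that add atoms: none
Why: Partial reduction of an alpha-silyloxy ester with i-Bu2AlH at −78 °C stops at the aldehyde because the aluminium hemiacetal persists until work-up, and the product has no alpha hydrogen and cannot self-condense.

Step 11
Reactants: 11 2-[(1S,2S)-2-acetyl-1,2-dimethylcyclopentyl]ethyl benzoate; 14 2-methyl-2-(triethylsilyloxy)propanal
Product: 15 2-[(1S,2S)-2-[3-hydroxy-4-methyl-4-(triethylsilyloxy)pentanoyl]-1,2-dimethylcyclopentyl]ethyl benzoate (both C14 epimers)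
Conditions: LiN(SiMe3)2, THF, −78 °C; then 14, −78 °C; AcOH quench at −78 °C
Reagents that add atoms: none
Why: The methyl group C13 is the only enolisable position of 11, so its lithium enolate adds to the non-enolisable aldehyde (directed aldol addition) to form C13–C14, and the cold quench prevents silyl migration in the aldolate.

Step 12
Reactants: 15 2-[(1S,2S)-2-[3-hydroxy-4-methyl-4-(triethylsilyloxy)pentanoyl]-1,2-dimethylcyclopentyl]ethyl benzoate
Product: 17 2-[(1S,2S)-1,2-dimethyl-2-[(2E)-4-methyl-4-(triethylsilyloxy)pent-2-enoyl]cyclopentyl]ethyl benzoate, via mesylate 16 (not isolated)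
Conditions: MsCl, Et3N, CH2Cl2, 0 °C; then DBU, 0 °C → rt
Reagents that add atoms: none
Why: Mesylation followed by base-induced E1cB elimination (aldol dehydration) gives the conjugated enone, and the bulky C15 substituent makes the E geometry at C13=C14 the only low-energy outcome.

Step 13
Reactants: 17 2-[(1S,2S)-1,2-dimethyl-2-[(2E)-4-methyl-4-(triethylsilyloxy)pent-2-enoyl]cyclopentyl]ethyl benzoate
Product: 18 (2E)-1-[(1S,2S)-2-(2-hydroxyethyl)-1,2-dimethylcyclopentyl]-4-methyl-4-(triethylsilyloxy)pent-2-en-1-one
Conditions: K2CO3 (0.5 equiv), MeOH, rt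
Reagents that add atoms: none
Why: Methanolysis of the benzoate (transesterification by methoxide from K2CO3/MeOH) frees the primary alcohol under conditions that the hindered enone, the tertiary silyl ether and the two quaternary centres should tolerate.

Step 14
Reactants: 18 (2E)-1-[(1S,2S)-2-(2-hydroxyethyl)-1,2-dimethylcyclopentyl]-4-methyl-4-(triethylsilyloxy)pent-2-en-1-one
Product: 19 2-[(1S,2S)-1,2-dimethyl-2-[(2E)-4-methyl-4-(triethylsilyloxy)pent-2-enoyl]cyclopentyl]acetaldehyde
Conditions: Dess–Martin periodinane, NaHCO3, CH2Cl2, 0 °C → rt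
Reagents that add atoms: none
Why: Dess–Martin oxidation converts the primary alcohol to the C5 aldehyde under buffered, non-enolising conditions, and no stereocentre is at risk because C7 is quaternary.

Step 15
Reactants: 20 2-allyl-6-methylphenol
Product: 21 2-methyl-6-(prop-2-en-1-yl)cyclohexa-2,5-diene-1,4-dione
Conditions: O2 (1 atm), Co(salen) (10 mol %), MeCN, rt
Reagents that add atoms: dioxygen, O=O
Why: Cobalt-salen-catalysed aerobic oxidation of a 2,6-dialkylphenol goes to the para-quinone because both ortho positions are blocked, so the second oxygen lands para to the first with no regiochemical choice.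

Step 16
Reactants: 21 2-methyl-6-(prop-2-en-1-yl)cyclohexa-2,5-diene-1,4-dione
Product: 22 2-methyl-6-(prop-2-en-1-yl)benzene-1,4-diol
Conditions: Na2S2O4, THF/H2O, rt, under argon
Reagents that add atoms: none
Why: Dithionite reduction of a benzoquinone to the hydroquinone is fast and selective and leaves the allyl group alone.

Step 17
Reactants: 22 2-methyl-6-(prop-2-en-1-yl)benzene-1,4-diol
Product: 23 1,4-bis(tert-butyldimethylsilyloxy)-2-methyl-6-(prop-2-en-1-yl)benzene
Conditions: t-BuMe2SiOTf (2.5 equiv), 2,6-lutidine, CH2Cl2, 0 °C → rt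
Reagents that add atoms: tert-butyldimethylsilyl trifluoromethanesulfonate, CC(C)(C)[Si](C)(C)OS(=O)(=O)C(F)(F)F
Why: A silyl triflate with 2,6-lutidine silylates even the phenol flanked by two ortho substituents (silyl ether protection), and aryl silyl ethers should withstand metathesis, the copper–boryl step and periodinane and leave with fluoride.

Step 18
Reactants: 24 2-methylprop-2-en-1-ol
Product: 25 methyl 2-methylprop-2-en-1-yl carbonate
Conditions: ClCO2Me, pyridine, CH2Cl2, 0 °C
Reagents that add atoms: methyl chloroformate, COC(Cl)=O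
Why: Acylation of the allylic alcohol with a chloroformate (carbonate formation) supplies the leaving group needed for the copper-catalysed borylation of step 20.

Step 19
Reactants: 23 1,4-bis(tert-butyldimethylsilyloxy)-2-methyl-6-(prop-2-en-1-yl)benzene; 25 methyl 2-methylprop-2-en-1-yl carbonate
Product: 26 4-[2,5-bis(tert-butyldimethylsilyloxy)-3-methylphenyl]-2-methylbut-2-en-1-yl methyl carbonate (E/Z mixture)
Conditions: second-generation Hoveyda–Grubbs catalyst [RuCl2(H2IMes)(=CH-C6H4-2-O-i-Pr)] (5 mol %), 25 (5 equiv), CH2Cl2, 40 °C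
Reagents that add atoms: none
Why: Cross-metathesis of a terminal alkene with an excess of a 1,1-disubstituted alkene that does not homodimerise is an established route to trisubstituted alkenes, and its E/Z outcome is irrelevant because both isomers give the same allylboronate in step 20.

Step 20
Reactants: 26 4-[2,5-bis(tert-butyldimethylsilyloxy)-3-methylphenyl]-2-methylbut-2-en-1-yl methyl carbonate
Product: 27 2-[1-[2,5-bis(tert-butyldimethylsilyloxy)-3-methylphenyl]-3-methylbut-3-en-2-yl]-4,4,5,5-tetramethyl-1,3,2-dioxaborolane (racemic)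
Conditions: CuCl (5 mol %), Xantphos (5 mol %), KO-t-Bu (10 mol %), B2pin2 (1.2 equiv), THF, rt
Reagents that add atoms: bis(pinacolato)diboron, CC1(C)OB(OC1(C)C)B1OC(C)(C)C(C)(C)O1
Why: Copper-catalysed gamma-selective boryl substitution of allylic carbonates (SN2'-type borylcupration and beta-alkoxide elimination) should place boron on the carbon bearing the arylmethyl group and move the alkene to the terminus, giving the alpha-substituted 2-methylallylboronate as a racemate whose configuration does not matter.

Step 21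
Reactants: 19 2-[(1S,2S)-1,2-dimethyl-2-[(2E)-4-methyl-4-(triethylsilyloxy)pent-2-enoyl]cyclopentyl]acetaldehyde; 27 racemic alpha-substituted 2-methylallylboronate
Product: 28 (2E)-1-[(1S,2S)-2-[(4Z)-6-[2,5-bis(tert-butyldimethylsilyloxy)-3-methylphenyl]-2-hydroxy-4-methylhex-4-en-1-yl]-1,2-dimethylcyclopentyl]-4-methyl-4-(triethylsilyloxy)pent-2-en-1-one (both C5 epimers)
Conditions: 27 (1.5 equiv), toluene, 25 → 40 °C; then aq NaHCO3
Reagents that add atoms: none
Why: Allylboration through a closed six-membered chair transition state joins the terminal CH2 of 27 (C4) to the aldehyde carbon (C5) in the presence of the hindered enone, and the arylmethyl group on the boron-bearing carbon sits axial to avoid allylic 1,2-strain with the 2-methyl group, which should translate into the Z geometry at C2=C3.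

Step 22
Reactants: 28 C5 alcohol (both epimers)
Product: 29 (2E)-1-[(1S,2S)-2-[(4Z)-6-[2,5-bis(tert-butyldimethylsilyloxy)-3-methylphenyl]-4-methyl-2-oxohex-4-en-1-yl]-1,2-dimethylcyclopentyl]-4-methyl-4-(triethylsilyloxy)pent-2-en-1-one
Conditions: Dess–Martin periodinane, NaHCO3, CH2Cl2, 0 °C
Reagents that add atoms: none
Why: Buffered Dess–Martin oxidation of the homoallylic alcohol should give the beta,gamma-unsaturated C5 ketone without acid or base strong enough to move the C2=C3 double bond into conjugation or to scramble its geometry.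

Step 23
Reactants: 29 tris-silyl ether of the target
Product: 30 (2E)-1-[(1S,2S)-2-[(4Z)-6-(2,5-dihydroxy-3-methylphenyl)-4-methyl-2-oxohex-4-en-1-yl]-1,2-dimethylcyclopentyl]-4-hydroxy-4-methylpent-2-en-1-one (CNP0212540.3)
Conditions: Bu4NF, AcOH (1:1, 3.5 equiv each), degassed THF, 0 °C → rt, under argon
Reagents that add atoms: none
Why: Fluoride-induced desilylation buffered with acetic acid should cleave both aryl silyl ethers and the tertiary triethylsilyl ether in one operation while keeping the medium near neutral, so that the beta,gamma-unsaturated ketone, the enone and the hydroquinone survive.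

**Compound list**

1 | 2,6-dimethylcyclohexan-1-one (cis/trans mixture) | CC1CCCC(C)C1=O | starting material
2 | allyl chloroformate | C=CCOC(Cl)=O | starting material
3 | 2,6-dimethylcyclohex-1-en-1-yl prop-2-en-1-yl carbonate (racemic) | C=CCOC(=O)OC1=C(C)CCCC1C | intermediate
4 | (2S)-2,6-dimethyl-2-(prop-2-en-1-yl)cyclohexan-1-one (both epimers at the other alpha carbon) | C=CC[C@]1(C)CCCC(C)C1=O | intermediate
5 | (6S)-2,6-dimethyl-6-(prop-2-en-1-yl)cyclohex-1-en-1-yl trifluoromethanesulfonate | C=CC[C@]1(C)CCCC(C)=C1OS(=O)(=O)C(F)(F)F | intermediate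
6 | (6S)-2,6-dimethyl-6-(2-oxoethyl)cyclohex-1-en-1-yl trifluoromethanesulfonate | O=CC[C@]1(C)CCCC(C)=C1OS(=O)(=O)C(F)(F)F | intermediate (not isolated)
7 | (6S)-6-(2-hydroxyethyl)-2,6-dimethylcyclohex-1-en-1-yl trifluoromethanesulfonate | OCC[C@]1(C)CCCC(C)=C1OS(=O)(=O)C(F)(F)F | intermediate
8 | 2-[(1S)-1,2,3-trimethylcyclohex-2-en-1-yl]ethan-1-ol | OCC[C@]1(C)CCCC(C)=C1C | intermediate
9 | 2-[(1R,2S,6S)-1,2,6-trimethyl-7-oxabicyclo[4.1.0]heptan-2-yl]ethan-1-ol | OCC[C@]1(C)CCC[C@]2(C)O[C@]12C | intermediate
10 | 2-[(1R,2S,6S)-1,2,6-trimethyl-7-oxabicyclo[4.1.0]heptan-2-yl]ethyl benzoate | O=C(OCC[C@]1(C)CCC[C@]2(C)O[C@]12C)c1ccccc1 | intermediate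
11 | 2-[(1S,2S)-2-acetyl-1,2-dimethylcyclopentyl]ethyl benzoate | O=C(OCC[C@]1(C)CCC[C@]1(C)C(C)=O)c1ccccc1 | intermediate
12 | methyl 2-hydroxy-2-methylpropanoate | COC(=O)C(C)(C)O | starting material
13 | methyl 2-methyl-2-(triethylsilyloxy)propanoate | COC(=O)C(C)(C)O[Si](CC)(CC)CC | intermediate
14 | 2-methyl-2-(triethylsilyloxy)propanal | O=CC(C)(C)O[Si](CC)(CC)CC | intermediate
15 | 2-[(1S,2S)-2-[3-hydroxy-4-methyl-4-(triethylsilyloxy)pentanoyl]-1,2-dimethylcyclopentyl]ethyl benzoate (C14 epimers) | O=C(OCC[C@]1(C)CCC[C@]1(C)C(=O)CC(O)C(C)(C)O[Si](CC)(CC)CC)c1ccccc1 | intermediate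
16 | 2-[(1S,2S)-2-[3-(methanesulfonyloxy)-4-methyl-4-(triethylsilyloxy)pentanoyl]-1,2-dimethylcyclopentyl]ethyl benzoate | O=C(OCC[C@]1(C)CCC[C@]1(C)C(=O)CC(OS(C)(=O)=O)C(C)(C)O[Si](CC)(CC)CC)c1ccccc1 | intermediate (not isolated)
17 | 2-[(1S,2S)-1,2-dimethyl-2-[(2E)-4-methyl-4-(triethylsilyloxy)pent-2-enoyl]cyclopentyl]ethyl benzoate | O=C(OCC[C@]1(C)CCC[C@]1(C)C(=O)/C=C/C(C)(C)O[Si](CC)(CC)CC)c1ccccc1 | intermediate
18 | (2E)-1-[(1S,2S)-2-(2-hydroxyethyl)-1,2-dimethylcyclopentyl]-4-methyl-4-(triethylsilyloxy)pent-2-en-1-one | OCC[C@]1(C)CCC[C@]1(C)C(=O)/C=C/C(C)(C)O[Si](CC)(CC)CC | intermediate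
19 | 2-[(1S,2S)-1,2-dimethyl-2-[(2E)-4-methyl-4-(triethylsilyloxy)pent-2-enoyl]cyclopentyl]acetaldehyde | O=CC[C@]1(C)CCC[C@]1(C)C(=O)/C=C/C(C)(C)O[Si](CC)(CC)CC | intermediate
20 | 2-allyl-6-methylphenol | C=CCc1cccc(C)c1O | starting material
21 | 2-methyl-6-(prop-2-en-1-yl)cyclohexa-2,5-diene-1,4-dione | C=CCC1=CC(=O)C=C(C)C1=O | intermediate
22 | 2-methyl-6-(prop-2-en-1-yl)benzene-1,4-diol | C=CCc1cc(O)cc(C)c1O | intermediate
23 | 1,4-bis(tert-butyldimethylsilyloxy)-2-methyl-6-(prop-2-en-1-yl)benzene | C=CCc1cc(O[Si](C)(C)C(C)(C)C)cc(C)c1O[Si](C)(C)C(C)(C)C | intermediate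
24 | 2-methylprop-2-en-1-ol | C=C(C)CO | starting material
25 | methyl 2-methylprop-2-en-1-yl carbonate | C=C(C)COC(=O)OC | intermediate
26 | 4-[2,5-bis(tert-butyldimethylsilyloxy)-3-methylphenyl]-2-methylbut-2-en-1-yl methyl carbonate (E/Z mixture) | COC(=O)OCC(C)=CCc1cc(O[Si](C)(C)C(C)(C)C)cc(C)c1O[Si](C)(C)C(C)(C)C | intermediate
27 | 2-[1-[2,5-bis(tert-butyldimethylsilyloxy)-3-methylphenyl]-3-methylbut-3-en-2-yl]-4,4,5,5-tetramethyl-1,3,2-dioxaborolane (racemic) | C=C(C)C(Cc1cc(O[Si](C)(C)C(C)(C)C)cc(C)c1O[Si](C)(C)C(C)(C)C)B1OC(C)(C)C(C)(C)O1 | intermediate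
28 | (2E)-1-[(1S,2S)-2-[(4Z)-6-[2,5-bis(tert-butyldimethylsilyloxy)-3-methylphenyl]-2-hydroxy-4-methylhex-4-en-1-yl]-1,2-dimethylcyclopentyl]-4-methyl-4-(triethylsilyloxy)pent-2-en-1-one (C5 epimers) | C/C(=C/Cc1cc(O[Si](C)(C)C(C)(C)C)cc(C)c1O[Si](C)(C)C(C)(C)C)CC(O)C[C@]1(C)CCC[C@]1(C)C(=O)/C=C/C(C)(C)O[Si](CC)(CC)CC | intermediate
29 | (2E)-1-[(1S,2S)-2-[(4Z)-6-[2,5-bis(tert-butyldimethylsilyloxy)-3-methylphenyl]-4-methyl-2-oxohex-4-en-1-yl]-1,2-dimethylcyclopentyl]-4-methyl-4-(triethylsilyloxy)pent-2-en-1-one | C/C(=C/Cc1cc(O[Si](C)(C)C(C)(C)C)cc(C)c1O[Si](C)(C)C(C)(C)C)CC(=O)C[C@]1(C)CCC[C@]1(C)C(=O)/C=C/C(C)(C)O[Si](CC)(CC)CC | intermediate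
30 | (2E)-1-[(1S,2S)-2-[(4Z)-6-(2,5-dihydroxy-3-methylphenyl)-4-methyl-2-oxohex-4-en-1-yl]-1,2-dimethylcyclopentyl]-4-hydroxy-4-methylpent-2-en-1-one | C/C(=C/Cc1cc(O)cc(C)c1O)CC(=O)C[C@]1(C)CCC[C@]1(C)C(=O)/C=C/C(C)(C)O | target

**Count**

Total steps: 23. Longest linear sequence: 15 steps (steps 1–8, 11–14, 21–23) from 2,6-dimethylcyclohexanone.

**Steps most likely to fail**

Step 6. The hydroxyl sits three bonds away from a hindered tetrasubstituted alkene, so delivery of oxygen through the vanadium alkoxide may lose its facial preference. Because step 8 passes the epoxide face on to C11, any such loss would end as the C11 epimer. The fallback replaces directed delivery by a covalent tether. It sets out from 8, which would be oxidised with PhI(OAc)2 and catalytic TEMPO in MeCN/H2O to 2-[(1S)-1,2,3-trimethylcyclohex-2-en-1-yl]acetic acid F1. Iodolactonisation (I2, NaHCO3, CH2Cl2/H2O, 0 °C) should give (3aS,7R,7aR)-7-iodo-3a,7,7a-trimethylhexahydro-1-benzofuran-2(3H)-one F2, since the carboxylate can reach the ring carbon next to C7 only from the arm face, with iodine entering anti. NaOMe in MeOH would open the lactone, and the freed alkoxide would displace the anti iodide to give methyl 2-[(1R,2S,6S)-1,2,6-trimethyl-7-oxabicyclo[4.1.0]heptan-2-yl]acetate F3 with the oxygen on the arm face. Reduction with i-Bu2AlH at −78 °C returns to the route at 9.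

Step 21. The hindered secondary boronate may add slowly, part of the reaction may pass through the chair with an equatorial arylmethyl group and erode the Z geometry, and the borylation of step 20 that feeds it may not be fully gamma-selective. The fallback fixes the alkene geometry before the C4–C5 bond is made. It sets out from 23, which would be cleaved by Lemieux–Johnson oxidation (OsO4 cat., NaIO4, 2,6-lutidine, dioxane/H2O) to 2-[2,5-bis(tert-butyldimethylsilyloxy)-3-methylphenyl]acetaldehyde F4. Still–Gennari olefination with ethyl 2-[bis(2,2,2-trifluoroethoxy)phosphoryl]propanoate, KN(SiMe3)2 and 18-crown-6 at −78 °C should give ethyl (2Z)-4-[2,5-bis(tert-butyldimethylsilyloxy)-3-methylphenyl]-2-methylbut-2-enoate F5. Reduction with i-Bu2AlH would give (2Z)-4-[2,5-bis(tert-butyldimethylsilyloxy)-3-methylphenyl]-2-methylbut-2-en-1-ol F6, and MsCl, LiCl and 2,4,6-collidine in DMF at 0 °C would give 1,4-bis(tert-butyldimethylsilyloxy)-2-[(2Z)-4-chloro-3-methylbut-2-en-1-yl]-6-methylbenzene F7. Metalation of F7 with activated barium (BaI2 reduced by lithium biphenylide) in THF at −78 °C and addition of aldehyde 19 at that temperature should proceed at the alpha carbon with retention of the Z geometry, returning to the route at 28.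

Step 23. With all three silyl ethers removed at the very end, fluoride basicity may move the C2=C3 bond into conjugation or trigger intramolecular aldol of the 1,5-diketone (C4 onto C12). Trace acid may close a chroman onto the trisubstituted alkene, and the free hydroquinone may oxidise in air. The fallback removes the silyl groups before the sensitive C5 ketone exists and uses the quinone as a temporary protecting state. It sets out from 28, which would be desilylated with Bu4NF/AcOH to (2E)-1-[(1S,2S)-2-[(4Z)-6-(2,5-dihydroxy-3-methylphenyl)-2-hydroxy-4-methylhex-4-en-1-yl]-1,2-dimethylcyclopentyl]-4-hydroxy-4-methylpent-2-en-1-one F8. Excess Dess–Martin periodinane with NaHCO3 would oxidise both the secondary alcohol and the hydroquinone to give 2-[(2Z)-6-[(1S,2S)-2-[(2E)-4-hydroxy-4-methylpent-2-enoyl]-1,2-dimethylcyclopentyl]-3-methyl-5-oxohex-2-en-1-yl]-6-methylcyclohexa-2,5-diene-1,4-dione F9. Neutral reduction of the quinone alone with Na2S2O4 in EtOAc/H2O returns to the route at 30.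

**Further compounds**

F1 | step 6 | 2-[(1S)-1,2,3-trimethylcyclohex-2-en-1-yl]acetic acid | OC(=O)C[C@]1(C)CCCC(C)=C1C
F2 | step 6 | (3aS,7R,7aR)-7-iodo-3a,7,7a-trimethylhexahydro-1-benzofuran-2(3H)-one | O=C1C[C@]2(C)CCC[C@@](C)(I)[C@]2(C)O1
F3 | step 6 | methyl 2-[(1R,2S,6S)-1,2,6-trimethyl-7-oxabicyclo[4.1.0]heptan-2-yl]acetate | COC(=O)C[C@]1(C)CCC[C@]2(C)O[C@]12C
F4 | step 21 | 2-[2,5-bis(tert-butyldimethylsilyloxy)-3-methylphenyl]acetaldehyde | O=CCc1cc(O[Si](C)(C)C(C)(C)C)cc(C)c1O[Si](C)(C)C(C)(C)C
F5 | step 21 | ethyl (2Z)-4-[2,5-bis(tert-butyldimethylsilyloxy)-3-methylphenyl]-2-methylbut-2-enoate | CCOC(=O)/C(C)=C\Cc1cc(O[Si](C)(C)C(C)(C)C)cc(C)c1O[Si](C)(C)C(C)(C)C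
F6 | step 21 | (2Z)-4-[2,5-bis(tert-butyldimethylsilyloxy)-3-methylphenyl]-2-methylbut-2-en-1-ol | OC/C(C)=C\Cc1cc(O[Si](C)(C)C(C)(C)C)cc(C)c1O[Si](C)(C)C(C)(C)C
F7 | step 21 | 1,4-bis(tert-butyldimethylsilyloxy)-2-[(2Z)-4-chloro-3-methylbut-2-en-1-yl]-6-methylbenzene | ClC/C(C)=C\Cc1cc(O[Si](C)(C)C(C)(C)C)cc(C)c1O[Si](C)(C)C(C)(C)C
F8 | step 23 | (2E)-1-[(1S,2S)-2-[(4Z)-6-(2,5-dihydroxy-3-methylphenyl)-2-hydroxy-4-methylhex-4-en-1-yl]-1,2-dimethylcyclopentyl]-4-hydroxy-4-methylpent-2-en-1-one | C/C(=C/Cc1cc(O)cc(C)c1O)CC(O)C[C@]1(C)CCC[C@]1(C)C(=O)/C=C/C(C)(C)O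
F9 | step 23 | 2-[(2Z)-6-[(1S,2S)-2-[(2E)-4-hydroxy-4-methylpent-2-enoyl]-1,2-dimethylcyclopentyl]-3-methyl-5-oxohex-2-en-1-yl]-6-methylcyclohexa-2,5-diene-1,4-dione | C/C(=C/CC1=CC(=O)C=C(C)C1=O)CC(=O)C[C@]1(C)CCC[C@]1(C)C(=O)/C=C/C(C)(C)O
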